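**Retrosynthetic overview**
1. Target 19 ⇐ angeloylation of the C1–OH (mixed anhydride) ⇐ desilylation ⇐ diacetylation of diol 14 (C4–OH, C9–OH).
2. 14 ⇐ catalyst-controlled reduction of the C4 ketone and isobutenylation of the C9 aldehyde of keto aldehyde 10.
3. 10 ⇐ key step: one-carbon ring expansion (alkoxy-radical β-scission) of bicyclo[3.1.0]hexenol 7; the ring-expanded C6 radical is trapped enantioselectively by crotonaldehyde (C6–C7 bond, C6 and C7 stereocentres).
4. 7 ⇐ cyclopropanation of the silyl dienol ether of (S)-4-silyloxy-2-methylcyclopentenone 3 ⇐ commercial (S)-4-silyloxycyclopentenone 1 (iodination, Negishi methylation).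
5. Ring order: cyclopentene (bought) → fused cyclopropane → six-membered ring by ring expansion; no other ring is made.

Assumption: 1 is bought as its TBS ether (the 4-hydroxycyclopentenone core has seven non-hydrogen atoms).
Atom labels follow the target: C1 = CH–OAng, C2=C3(Me), C4 = CH–OAc, C5 = CH2, C6 = ring CH carrying the chain C7(Me)–C8H2–C9(OAc)–C10=C11Me2. The target is (1S,4R,6S,7R,9R), with C1–O and C4–O cis and the side chain trans to both.

Step 1
Reactants: 1 (4S)-4-[(tert-butyldimethylsilyl)oxy]cyclopent-2-en-1-one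
Product: 2 (4S)-4-[(tert-butyldimethylsilyl)oxy]-2-iodocyclopent-2-en-1-one
Conditions: I2 (1.5 equiv), pyridine/CH2Cl2 1:1, 0 °C → rt
Reagents that add atoms: iodine, II
Why: Johnson α-iodination (pyridine conjugate addition, iodination of the enolate, E1cB loss of pyridine) puts iodine only on the enone α-carbon; the C–OTBS stereocentre is not involved.

Step 2
Reactants: 2 (4S)-4-[(tert-butyldimethylsilyl)oxy]-2-iodocyclopent-2-en-1-one
Product: 3 (4S)-4-[(tert-butyldimethylsilyl)oxy]-2-methylcyclopent-2-en-1-one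
Conditions: MeZnCl (1.5 equiv), PdCl2(dppf) (5 mol %), THF, 0 °C → rt
Reagents that add atoms: methylzinc chloride, C[Zn]Cl
Why: Negishi cross-coupling of the α-iodoenone under neutral conditions, so no base is present that could eliminate the β-silyloxy group; the stereocentre is unchanged.

Step 3
Reactants: 3 (4S)-4-[(tert-butyldimethylsilyl)oxy]-2-methylcyclopent-2-en-1-one
Product: 5 tert-butyldimethyl{[(1R)-3-methyl-4-(trimethylsilyloxy)cyclopenta-2,4-dien-1-yl]oxy}silane, via lithium dienolate 4 (not isolated)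
Conditions: LDA (1.1 equiv), TMSCl (internal quench), THF, −78 °C; pentane filtration; used at once below −20 °C
Reagents that add atoms: chlorotrimethylsilane, C[Si](C)(C)Cl
Why: Kinetic α′-deprotonation with LDA and O-silylation of the cross-conjugated dienolate (silyl enol ether formation) at −78 °C, cold enough to suppress silanolate β-elimination and [1,5]-H shift, so the C–OTBS centre keeps its configuration (the descriptor changes to R only through CIP priorities).

Step 4
Reactants: 5 tert-butyldimethyl{[(1R)-3-methyl-4-(trimethylsilyloxy)cyclopenta-2,4-dien-1-yl]oxy}silane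
Product: 7 (1R,4R,5S)-4-[(tert-butyldimethylsilyl)oxy]-2-methylbicyclo[3.1.0]hex-2-en-1-ol, via cyclopropyl trimethylsilyl ether 6 (not isolated)
Conditions: Et2Zn, CH2I2, CH2Cl2, −20 → 0 °C; then K2CO3 (cat.), MeOH, 0 °C, 15 min
Reagents that add atoms: diiodomethane, ICI
Why: Furukawa–Simmons–Smith cyclopropanation occurs at the electron-rich silyl enol ether C=C rather than the trisubstituted C2=C3 alkene, anti to OTBS (these ring-fusion centres are erased again in step 5), and brief methanolysis removes only the TMS group.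

Step 5
Reactants: 7 (1R,4R,5S)-4-[(tert-butyldimethylsilyl)oxy]-2-methylbicyclo[3.1.0]hex-2-en-1-ol; 8 (E)-but-2-enal (crotonaldehyde)
Product: 10 (3R)-3-[(1S,2S)-2-[(tert-butyldimethylsilyl)oxy]-4-methyl-5-oxocyclohex-3-en-1-yl]butanal, via ring-expanded 5-oxocyclohexenyl radical 9 (not isolated)
Conditions: 8 (3 equiv), (S)-α,α-bis[3,5-bis(trifluoromethyl)phenyl]prolinol TMS ether (20 mol %), TFA (20 mol %), 9-mesityl-10-methylacridinium BF4 (3 mol %), MeCN/H2O 20:1, 450 nm LED, −10 °C
Reagents that add atoms: none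
Why: Proposed new method: in a photoredox/iminium dual cycle the excited acridinium oxidises the strained 1-alkenylcyclopropanol 7 (SET, loss of H+), the cyclopropyloxy radical cleaves its internal C–C bond (one-carbon ring expansion driven by strain release and formation of the conjugated enone) to the secondary radical 9, which adds to the (S)-diarylprolinol iminium ion of crotonaldehyde on the face opposite the diarylmethyl group (C7 = R) and anti to the neighbouring OTBS (C6 = S, trans to C1–O), and the α-iminyl radical cation is reduced by the acridinyl radical to the enamine, which is protonated and hydrolysed (redox-neutral, no by-product); the closest known reaction types are the Saegusa–Ito-type ring-enlarging oxidation of bicyclic cyclopropanols with Giese trapping and the enantioselective iminium-ion β-alkylation of aromatic enals with monocyclic cyclopropanols, whereas a fused, ring-expanding cyclopropanol with an aliphatic enal is untested.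

Step 6
Reactants: 10 (3R)-3-[(1S,2S)-2-[(tert-butyldimethylsilyl)oxy]-4-methyl-5-oxocyclohex-3-en-1-yl]butanal; 11 1-bromo-2-methylprop-1-ene
Product: 13 (4S,5S)-4-[(tert-butyldimethylsilyl)oxy]-5-[(2R,4R)-4-hydroxy-6-methylhept-5-en-2-yl]-2-methylcyclohex-2-en-1-one, via alkenylchromium(III) dichloride 12 (not isolated)
Conditions: 11 (2 equiv), CrCl2 (4 equiv), chiral oxazoline–sulfonamide ligand (Kishi type, antipode giving 9R; 4.4 equiv), Et3N (4.4 equiv), NiCl2 (2 mol %), THF, rt
Reagents that add atoms: none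
Why: Nozaki–Hiyama–Kishi alkenylation adds the alkenyl–Cr(III) species only to the aldehyde (enone ketone and silyl ether inert), and the chiral ligand on chromium directs Si-face addition to set C9 (R) independently of the remote C7 centre.

Step 7
Reactants: 13 (4S,5S)-4-[(tert-butyldimethylsilyl)oxy]-5-[(2R,4R)-4-hydroxy-6-methylhept-5-en-2-yl]-2-methylcyclohex-2-en-1-one
Product: 14 (1R,4S,5S)-4-[(tert-butyldimethylsilyl)oxy]-5-[(2R,4R)-4-hydroxy-6-methylhept-5-en-2-yl]-2-methylcyclohex-2-en-1-ol
Conditions: (S)-Me-CBS (0.5 equiv), catecholborane (3 equiv), toluene, −78 °C; MeOH, aq. NaOH work-up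
Reagents that add atoms: none
Why: Corey–Bakshi–Shibata reduction with C3 (α-methyl alkenyl) as the large and C5H2 as the small group, so the (S)-oxazaborolidine delivers hydride to give the (4R)-alcohol, cis to C1–O and trans to the side chain, by catalyst control over the intrinsic axial-attack preference; the s-trans enone cannot undergo 1,4-reduction and the free C9–OH only consumes borane.

Step 8
Reactants: 14 (1R,4S,5S)-4-[(tert-butyldimethylsilyl)oxy]-5-[(2R,4R)-4-hydroxy-6-methylhept-5-en-2-yl]-2-methylcyclohex-2-en-1-ol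
Product: 15 (1R,4S,5S)-5-[(2R,4R)-4-acetoxy-6-methylhept-5-en-2-yl]-4-[(tert-butyldimethylsilyl)oxy]-2-methylcyclohex-2-en-1-yl acetate
Conditions: Ac2O (4 equiv), pyridine, DMAP (cat.), CH2Cl2, 0 °C → rt
Reagents that add atoms: acetic anhydride, CC(=O)OC(C)=O
Why: DMAP-catalysed acetylation of both secondary allylic alcohols while C1–O stays masked as the TBS ether; no stereocentre is touched.

Step 9
Reactants: 15 (1R,4S,5S)-5-[(2R,4R)-4-acetoxy-6-methylhept-5-en-2-yl]-4-[(tert-butyldimethylsilyl)oxy]-2-methylcyclohex-2-en-1-yl acetate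
Product: 16 (1R,4S,5S)-5-[(2R,4R)-4-acetoxy-6-methylhept-5-en-2-yl]-4-hydroxy-2-methylcyclohex-2-en-1-yl acetate
Conditions: HF·pyridine, pyridine/THF, 0 °C → rt
Reagents that add atoms: none
Why: Fluoride cleavage of the secondary TBS ether under buffered, non-basic conditions that leave both acetates in place and avoid acyl migration.

Step 10
Reactants: 16 (1R,4S,5S)-5-[(2R,4R)-4-acetoxy-6-methylhept-5-en-2-yl]-4-hydroxy-2-methylcyclohex-2-en-1-yl acetate; 17 angelic acid, (2Z)-2-methylbut-2-enoic acid
Product: 19 (1S,4R,6S)-4-acetoxy-6-[(2R,4R)-4-acetoxy-6-methylhept-5-en-2-yl]-3-methylcyclohex-2-en-1-yl (2Z)-2-methylbut-2-enoate, via mixed anhydride 18 (not isolated)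
Conditions: 17 (3 equiv), 2,4,6-trichlorobenzoyl chloride (3 equiv), Et3N (6 equiv), toluene, rt, 2 h; then 16, 75 °C (no DMAP)
Reagents that add atoms: none
Why: Yamaguchi-type esterification in which the alcohol attacks the unhindered angeloyl carbonyl of the mixed anhydride, and leaving out a nucleophilic catalyst prevents Z→E isomerisation to the tiglate.

**Compound list**
1 | (4S)-4-[(tert-butyldimethylsilyl)oxy]cyclopent-2-en-1-one | CC(C)(C)[Si](C)(C)O[C@@H]1C=CC(=O)C1 | starting material
2 | (4S)-4-[(tert-butyldimethylsilyl)oxy]-2-iodocyclopent-2-en-1-one | CC(C)(C)[Si](C)(C)O[C@@H]1C=C(I)C(=O)C1 | intermediate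
3 | (4S)-4-[(tert-butyldimethylsilyl)oxy]-2-methylcyclopent-2-en-1-one | CC(C)(C)[Si](C)(C)O[C@@H]1C=C(C)C(=O)C1 | intermediate
4 | lithium (3R)-3-[(tert-butyldimethylsilyl)oxy]-5-methylcyclopenta-1,4-dien-1-olate | CC(C)(C)[Si](C)(C)O[C@@H]1C=C(C)C([O-])=C1.[Li+] | intermediate
5 | tert-butyldimethyl{[(1R)-3-methyl-4-(trimethylsilyloxy)cyclopenta-2,4-dien-1-yl]oxy}silane | CC(C)(C)[Si](C)(C)O[C@@H]1C=C(C)C(O[Si](C)(C)C)=C1 | intermediate
6 | tert-butyldimethyl{[(1R,4R,5S)-2-methyl-1-(trimethylsilyloxy)bicyclo[3.1.0]hex-2-en-4-yl]oxy}silane (cyclopropane anti to OTBS) | CC(C)(C)[Si](C)(C)O[C@@H]1C=C(C)[C@@]2(O[Si](C)(C)C)C[C@@H]12 | intermediate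
7 | (1R,4R,5S)-4-[(tert-butyldimethylsilyl)oxy]-2-methylbicyclo[3.1.0]hex-2-en-1-ol | CC(C)(C)[Si](C)(C)O[C@@H]1C=C(C)[C@@]2(O)C[C@@H]12 | intermediate
8 | (E)-but-2-enal (crotonaldehyde) | C/C=C/C=O | starting material
9 | (2S)-2-[(tert-butyldimethylsilyl)oxy]-4-methyl-5-oxocyclohex-3-en-1-yl radical | CC(C)(C)[Si](C)(C)O[C@@H]1C=C(C)C(=O)C[CH]1 | intermediate
10 | (3R)-3-[(1S,2S)-2-[(tert-butyldimethylsilyl)oxy]-4-methyl-5-oxocyclohex-3-en-1-yl]butanal | CC(C)(C)[Si](C)(C)O[C@@H]1C=C(C)C(=O)C[C@H]1[C@H](C)CC=O | intermediate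
11 | 1-bromo-2-methylprop-1-ene | CC(C)=CBr | starting material
12 | (2-methylprop-1-en-1-yl)chromium(III) dichloride (chiral ligand omitted) | CC(C)=C[Cr](Cl)Cl | intermediate
13 | (4S,5S)-4-[(tert-butyldimethylsilyl)oxy]-5-[(2R,4R)-4-hydroxy-6-methylhept-5-en-2-yl]-2-methylcyclohex-2-en-1-one | CC(C)(C)[Si](C)(C)O[C@@H]1C=C(C)C(=O)C[C@H]1[C@H](C)C[C@@H](O)C=C(C)C | intermediate
14 | (1R,4S,5S)-4-[(tert-butyldimethylsilyl)oxy]-5-[(2R,4R)-4-hydroxy-6-methylhept-5-en-2-yl]-2-methylcyclohex-2-en-1-ol | CC(C)(C)[Si](C)(C)O[C@@H]1C=C(C)[C@H](O)C[C@H]1[C@H](C)C[C@@H](O)C=C(C)C | intermediate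
15 | (1R,4S,5S)-5-[(2R,4R)-4-acetoxy-6-methylhept-5-en-2-yl]-4-[(tert-butyldimethylsilyl)oxy]-2-methylcyclohex-2-en-1-yl acetate | CC(C)(C)[Si](C)(C)O[C@@H]1C=C(C)[C@H](OC(C)=O)C[C@H]1[C@H](C)C[C@H](C=C(C)C)OC(C)=O | intermediate
16 | (1R,4S,5S)-5-[(2R,4R)-4-acetoxy-6-methylhept-5-en-2-yl]-4-hydroxy-2-methylcyclohex-2-en-1-yl acetate | O[C@@H]1C=C(C)[C@H](OC(C)=O)C[C@H]1[C@H](C)C[C@H](C=C(C)C)OC(C)=O | intermediate
17 | angelic acid, (2Z)-2-methylbut-2-enoic acid | C/C=C(/C)C(=O)O | starting material
18 | (2Z)-2-methylbut-2-enoic 2,4,6-trichlorobenzoic anhydride | C/C=C(/C)C(=O)OC(=O)c1c(Cl)cc(Cl)cc1Cl | intermediate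
19 | (1S,4R,6S)-4-acetoxy-6-[(2R,4R)-4-acetoxy-6-methylhept-5-en-2-yl]-3-methylcyclohex-2-en-1-yl (2Z)-2-methylbut-2-enoate | C/C=C(/C)C(=O)O[C@@H]1C=C(C)[C@H](OC(C)=O)C[C@H]1[C@H](C)C[C@H](C=C(C)C)OC(C)=O | target

**Step count and risks**
Total steps: 10. Longest linear sequence: 10 steps (1 → 19); compounds 8, 11 and 17 are bought.

Most likely to fail, in this order:

Step 5 (the proposed new ring-expansion/iminium trapping). The radical adduct may fragment back before it is reduced, the enamine may close by aldol reaction onto the C4 ketone, or C7 selectivity may be low with an aliphatic enal. The fallback uses known chemistry and moves the C7 stereocentre into a separate step. It sets out from 7, which is oxidised with stoichiometric Mn(III) tris(picolinate) in DMF at 0 °C in the presence of Bu3SnH and but-2-ynal. This is the established Mn(III) ring-enlarging generation of β-keto radicals from bicyclic cyclopropanols with tin-hydride-mediated Giese trapping. It gives the β,β-disubstituted enal (2E)-3-[(1S,2R)-2-[(tert-butyldimethylsilyl)oxy]-4-methyl-5-oxocyclohex-3-en-1-yl]but-2-enal F1 together with its 2Z isomer, with C6 again set anti to OTBS. An E/Z-convergent organocatalytic transfer hydrogenation of F1 (chiral imidazolidinone salt of the antipode giving 7R, Hantzsch ester, CHCl3, −30 °C) then sets C7 and delivers 10, where the route is rejoined.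

Step 4 (cyclopropanation of the isolated diene). Compound 5 is a 5-substituted 2-siloxycyclopentadiene that can undergo [1,5]-H shift (loss of the C–OTBS stereocentre) or dimerise, the carbenoid may also attack C2=C3, and 7 can ring-open with base. The fallback avoids the neutral diene: it sets out from 3, which is deprotonated as before to lithium dienolate 4 and cyclopropanated in the same flask at −78 → −30 °C with the samarium carbenoid from Sm metal and CH2I2 (direct enolate cyclopropanation to cyclopropanols). This gives lithium (1R,4R,5S)-4-[(tert-butyldimethylsilyl)oxy]-2-methylbicyclo[3.1.0]hex-2-en-1-olate F2, which is protonated on NH4Cl work-up to 7, where the route is rejoined.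

Step 7 (CBS reduction against the substrate bias). Small hydrides prefer axial attack, which gives the C4 epimer, so the catalyst may not override the ring. The fallback accepts the substrate preference and inverts afterwards. It sets out from 13, which is acetylated at C9–OH (Ac2O, pyridine, DMAP) to (4R,6R)-6-[(1S,2S)-2-[(tert-butyldimethylsilyl)oxy]-4-methyl-5-oxocyclohex-3-en-1-yl]-2-methylhept-2-en-4-yl acetate F3. Luche reduction (NaBH4, CeCl3, MeOH, −78 °C) then gives the equatorial alcohol (4R,6R)-6-[(1S,2S,5S)-2-[(tert-butyldimethylsilyl)oxy]-5-hydroxy-4-methylcyclohex-3-en-1-yl]-2-methylhept-2-en-4-yl acetate F4. Mitsunobu reaction of F4 with acetic acid (PPh3, DIAD, THF, 0 °C) inverts C4 and gives diacetate 15, where the route is rejoined.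

**Further compounds**
F1 | step 5 | (2E)-3-[(1S,2R)-2-[(tert-butyldimethylsilyl)oxy]-4-methyl-5-oxocyclohex-3-en-1-yl]but-2-enal (formed with its 2Z isomer) | CC(C)(C)[Si](C)(C)O[C@@H]1C=C(C)C(=O)C[C@H]1/C(C)=C/C=O
F2 | step 4 | lithium (1R,4R,5S)-4-[(tert-butyldimethylsilyl)oxy]-2-methylbicyclo[3.1.0]hex-2-en-1-olate | CC(C)(C)[Si](C)(C)O[C@@H]1C=C(C)[C@@]2([O-])C[C@@H]12.[Li+]
F3 | step 7 | (4R,6R)-6-[(1S,2S)-2-[(tert-butyldimethylsilyl)oxy]-4-methyl-5-oxocyclohex-3-en-1-yl]-2-methylhept-2-en-4-yl acetate | CC(C)(C)[Si](C)(C)O[C@@H]1C=C(C)C(=O)C[C@H]1[C@H](C)C[C@H](C=C(C)C)OC(C)=O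
F4 | step 7 | (4R,6R)-6-[(1S,2S,5S)-2-[(tert-butyldimethylsilyl)oxy]-5-hydroxy-4-methylcyclohex-3-en-1-yl]-2-methylhept-2-en-4-yl acetate | CC(C)(C)[Si](C)(C)O[C@@H]1C=C(C)[C@@H](O)C[C@H]1[C@H](C)C[C@H](C=C(C)C)OC(C)=O
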